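The rate constants are assumed; the result is computed.

At late times a closed flask loses its intermediate through step 2, so a run of 15 min has to be placed on one side of the turn or the other.

    starting material → intermediate (k1 = 0.084 /min)
    intermediate → product (k2 = 0.019 /min)
    starting material ⇌ dormant form (K3 = 0.85, k3 = 0.025 /min)
    starting material + product ⇌ idle adduct, settled at all times (K4 = 0.53 /M)

| setting | Sunday's | Tuesday's |
|---|---|---|
| starting material | 0.50 M | 0.50 M |
| remark | a single well-mixed tank run continuously and read at steady state, 15 min in it on average | a closed flask charged with all of it at once and left for 15 min |
| time |  | 15 min |

* the set-up with the highest amount of intermediate at the outlet or at the end, in percent of the starting material put in ("none" if the first two lie within 2 percentage points) (Sunday's / Tuesday's / none)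
* amount of intermediate at the outlet or at the end, in percent of the starting material put in, Sunday's
* amount of intermediate at the outlet or at the end, in percent of the starting material put in, Tuesday's

- in percentages every species weighs as the starting material in it: one idle adduct counts as two
- for product the idle adduct is counted in
- the stated concentrations are those of everything mixed, before any reaction; amounts are the same in each set-up
- in an amount of product, one idle adduct counts as one product
- run time (Tuesday's): 15 min

The turn comes where making equals loss, 0.084 /min times c(starting material) against 0.019 /min times c(intermediate). The crossing ratio, the c(intermediate)/c(starting material) at which a closed flask's intermediate stops rising, is therefore the step 1 constant over the step 2 constant, 4.42.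

This reckoning sets up a small table with two columns, Sunday's tank and Tuesday's flask. It drops the idle adduct and treats the dormant form as a one-way sink, so starting material falls with 0.109 /min.

Row one, starting material left, reads 38.0% for the tank and 19.5% for the flask. Tuesday's flask has less starting material left than Sunday's tank.

Row two, intermediate, reads 37.2% against 52.0%. That gap of 15 percentage points in favour of the flask is wider than the margin.

Row three, the ratio of row two to row one, reads 0.981 against 2.67. The flask's ratio is lower than the crossing ratio, so at the end of its run Tuesday's intermediate is still climbing. This reckoning commits to Tuesday's.

The forecast also names Tuesday's, with 38.5% for Sunday's tank and 53.2% for Tuesday's flask. Both values are higher than this table's, and its grounds include that “the tank runs entirely at outlet concentrations”.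

The simulation gives Tuesday's, with 38.5% in Sunday's tank and 53.1% in Tuesday's flask. Tuesday's flask ends with 21.8% starting material, so its ratio reads 2.44. That is lower than the crossing ratio 4.42, and making still exceeds loss at that moment. Left for 150 min, the same flask holds 10.0% intermediate, less than at the end of its run, so it has gone past the crossing; an intermediate still falling there puts its starting material below 2.26% of the charge.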